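**Plan**
- Retrosynthesis: (a) both aryl–C bonds at the central CH are cut, giving two identical chroman ketones 11 and 6-methylheptanal 12; (b) in each chroman the C3–C4 bond is cut and an NH placed between the two carbons (seven-membered 2,3,4,5-tetrahydro-1,4-benzoxazepine 8); (c) in 8 the O1–C2 bond and the aryl–CH2–N unit are cut (phenol 5, formaldehyde, 2,2-dimethylaziridine 6); (d) the aryl–acyl bond is cut (phloroglucinol 2, acid 1).
- Forward: acylation of 2; bis-benzylation, which leaves only the ketone-chelated OH free and so fixes the ring oxygen ortho to the acyl group; Mannich aminomethylation; aziridine-to-oxazepine expansion; nitrogen deletion (oxazepine to dihydropyran); hydrogenolysis; the aldehyde then joins two halves at C6.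
- Feature used: in the dihydropyran ring, C4 is a benzylic CH2 on the trioxygenated benzene ring and C3 is a CH2 beside the quaternary, O-bearing C2. A C3–NH–C4 amine therefore gives, after loss of N2, a stabilised benzylic radical and a primary radical that the O1–C2–aryl tether holds together for closure of the six-membered ring.
- Stereochemistry: both (R)-centres come from (R)-2-methylbutanoic acid 1 and are carried unchanged; the central CH bears two identical aryl groups and is no stereocentre.

Key step: step 5

Assumption: (R)-2-methylbutanoic acid 1, 2,2-dimethylaziridine 6 and 6-methylheptanal 12 are taken as purchasable.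

Step 1
Reactants: 1 (R)-2-methylbutanoic acid; 2 phloroglucinol (benzene-1,3,5-triol)
Product: 4 (2R)-1-(2,4,6-trihydroxyphenyl)-2-methylbutan-1-one, via (R)-2-methylbutanoyl chloride 3 (not isolated)
Conditions: 1, (COCl)2, cat. DMF, CH2Cl2, 0 °C to rt, evaporate; then 2, AlCl3, PhNO2/CH2Cl2, 0 °C to rt; 1 M HCl
Reagents that add atoms: none
Why: Friedel–Crafts C-acylation of the threefold-symmetric triol can give only one monoketone, and the acid chloride is made and used cold so that the purchased (R)-centre should not epimerise through a ketene.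

Step 2
Reactants: 4 (2R)-1-(2,4,6-trihydroxyphenyl)-2-methylbutan-1-one
Product: 5 (2R)-1-[2,4-bis(benzyloxy)-6-hydroxyphenyl]-2-methylbutan-1-one
Conditions: BnBr (2.1 equiv), K2CO3 (2.2 equiv), DMF, 0 °C to rt
Reagents that add atoms: benzyl bromide BrCc1ccccc1
Why: Williamson etherification should take the para-OH and one of the two equivalent ortho-OH groups, while the OH hydrogen-bonded to the ketone stays free, so the only phenol left is the oxygen that must become ring oxygen O1.

Step 3
Reactants: 5 (2R)-1-[2,4-bis(benzyloxy)-6-hydroxyphenyl]-2-methylbutan-1-one; 6 2,2-dimethylaziridine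
Product: 7 (2R)-1-{4,6-bis(benzyloxy)-3-[(2,2-dimethylaziridin-1-yl)methyl]-2-hydroxyphenyl}-2-methylbutan-1-one
Conditions: (CH2O)n (1.2 equiv), 6 (1.3 equiv), EtOH, 45 °C, no acid; used crude
Reagents that add atoms: formaldehyde (as paraformaldehyde) C=O
Why: Phenolic Mannich aminomethylation, in which the free OH should direct the formaldehyde/aziridine electrophile by hydrogen bonding to the neighbouring ring carbon (between the OH and a benzyloxy group), while the neutral medium keeps the aziridine closed.

Step 4
Reactants: 7 (2R)-1-{4,6-bis(benzyloxy)-3-[(2,2-dimethylaziridin-1-yl)methyl]-2-hydroxyphenyl}-2-methylbutan-1-one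
Product: 8 (2R)-1-[6,8-bis(benzyloxy)-2,2-dimethyl-2,3,4,5-tetrahydro-1,4-benzoxazepin-9-yl]-2-methylbutan-1-one
Conditions: (CF3)2CHOH, 0.01 M, 25 to 50 °C
Reagents that add atoms: none
Why: Proposed new method: in hexafluoroisopropanol the phenol proton, relayed by the solvent, turns the aziridine into an aziridinium ion whose tertiary C–N bond ionises in an SN1-like way, and the phenol oxygen, held about 3 Å away by the N–CH2–aryl tether, captures the tertiary carbon from the front side, whereas in-line SN2 attack at either aziridine carbon is geometrically closed (endo-tet), so only the tertiary aryl ether and the seven-membered ring should form; the closest known reaction types are the acid-promoted Heine ring expansion of N-acyl-2,2-dimethylaziridines to 5,5-dimethyl-2-oxazolines, where an oxygen held on nitrogen likewise captures the tertiary aziridine carbon, and the acid opening of 2,2-dimethylaziridine by O-nucleophiles at the tertiary carbon.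

Step 5
Reactants: 8 (2R)-1-[6,8-bis(benzyloxy)-2,2-dimethyl-2,3,4,5-tetrahydro-1,4-benzoxazepin-9-yl]-2-methylbutan-1-one
Product: 10 (2R)-1-[5,7-bis(benzyloxy)-2,2-dimethyl-3,4-dihydro-2H-chromen-8-yl]-2-methylbutan-1-one, via cyclic isodiazene 9 (not isolated)
Conditions: N-(benzyloxy)-N-(pivaloyloxy)-4-(trifluoromethyl)benzamide (1.5 equiv), THF, 45 °C
Reagents that add atoms: none
Why: The secondary amine attacks the electrophilic nitrogen of the anomeric amide with loss of pivalate, and a HERON-type shift of the benzyloxy group to the acyl carbon releases benzyl 4-(trifluoromethyl)benzoate and the cyclic isodiazene 9, which extrudes N2. The closest known reaction type is the nitrogen deletion of benzo-fused cyclic secondary benzylic amines (tetrahydroisoquinoline to indane). The six-membered dihydropyran ring is closed by recombination of the short-lived singlet 1,6-diradical (benzylic C4 radical and primary C3 radical), so the seven-membered oxazepine contracts by one atom; this is a radical–radical coupling and not an exo or endo cyclisation. No stereocentre is formed, and the remote (R)-centre should not be touched under neutral conditions at 45 °C. The step needs N2 loss to outrun isodiazene-to-hydrazone tautomerisation and C–C recombination to outrun β-scission of the β-aryloxy primary radical; the first is secured by the weak benzylic C–N bond on the trioxygenated ring, the second by the O1–C2–aryl tether that keeps both radical centres in one molecule.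

Step 6
Reactants: 10 (2R)-1-[5,7-bis(benzyloxy)-2,2-dimethyl-3,4-dihydro-2H-chromen-8-yl]-2-methylbutan-1-one
Product: 11 (2R)-1-(5,7-dihydroxy-2,2-dimethyl-3,4-dihydro-2H-chromen-8-yl)-2-methylbutan-1-one
Conditions: H2 (1 atm), 10% Pd/C, EtOAc/EtOH, rt
Reagents that add atoms: none
Why: Hydrogenolysis of both benzyl aryl ethers should leave the hindered, hydrogen-bonded aryl ketone and the chroman untouched, and it is placed after the nitrogen deletion because the benzylic C–N bond of 8 would not survive it.

Step 7
Reactants: 11 (2R)-1-(5,7-dihydroxy-2,2-dimethyl-3,4-dihydro-2H-chromen-8-yl)-2-methylbutan-1-one (2 equiv); 12 6-methylheptanal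
Product: 15 1,1'-[(6-methylheptane-1,1-diyl)bis(5,7-dihydroxy-2,2-dimethyl-3,4-dihydro-2H-chromene-6,8-diyl)]bis[(2R)-2-methylbutan-1-one] (target), via benzylic carbinol 13 (not isolated), via ortho-quinone methide 14 (not isolated)
Conditions: 12 (0.5 equiv), TsOH·H2O (10 mol %), CH2Cl2, 4 Å MS, rt
Reagents that add atoms: none
Why: Acid-catalysed Friedel–Crafts hydroxyalkylation at C6, the only free and doubly OH-activated ring position, should give carbinol 13, which dehydrates to the ortho-quinone methide 14 and is captured at C6 of a second molecule of 11; the new central carbon carries two identical (R)-configured aryl groups and is no stereocentre, so one stereoisomer is expected.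

**Compound list**
1 | (R)-2-methylbutanoic acid | CC[C@@H](C)C(=O)O | starting material
2 | phloroglucinol (benzene-1,3,5-triol) | Oc1cc(O)cc(O)c1 | starting material
3 | (R)-2-methylbutanoyl chloride (not isolated) | CC[C@@H](C)C(=O)Cl | intermediate
4 | (2R)-1-(2,4,6-trihydroxyphenyl)-2-methylbutan-1-one | CC[C@@H](C)C(=O)c1c(O)cc(O)cc1O | intermediate
5 | (2R)-1-[2,4-bis(benzyloxy)-6-hydroxyphenyl]-2-methylbutan-1-one | CC[C@@H](C)C(=O)c1c(O)cc(OCc2ccccc2)cc1OCc1ccccc1 | intermediate
6 | 2,2-dimethylaziridine | CC1(C)CN1 | starting material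
7 | (2R)-1-{4,6-bis(benzyloxy)-3-[(2,2-dimethylaziridin-1-yl)methyl]-2-hydroxyphenyl}-2-methylbutan-1-one | CC[C@@H](C)C(=O)c1c(O)c(CN2CC2(C)C)c(OCc2ccccc2)cc1OCc1ccccc1 | intermediate
8 | (2R)-1-[6,8-bis(benzyloxy)-2,2-dimethyl-2,3,4,5-tetrahydro-1,4-benzoxazepin-9-yl]-2-methylbutan-1-one | CC[C@@H](C)C(=O)c1c2OC(C)(C)CNCc2c(OCc2ccccc2)cc1OCc1ccccc1 | intermediate
9 | cyclic isodiazene (1,1-diazene) of 8, N4 carrying the terminal nitrogen (not isolated) | CC[C@@H](C)C(=O)c1c2OC(C)(C)C[N+](=[N-])Cc2c(OCc2ccccc2)cc1OCc1ccccc1 | intermediate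
10 | (2R)-1-[5,7-bis(benzyloxy)-2,2-dimethyl-3,4-dihydro-2H-chromen-8-yl]-2-methylbutan-1-one | CC[C@@H](C)C(=O)c1c2OC(C)(C)CCc2c(OCc2ccccc2)cc1OCc1ccccc1 | intermediate
11 | (2R)-1-(5,7-dihydroxy-2,2-dimethyl-3,4-dihydro-2H-chromen-8-yl)-2-methylbutan-1-one | CC[C@@H](C)C(=O)c1c2OC(C)(C)CCc2c(O)cc1O | intermediate
12 | 6-methylheptanal | CC(C)CCCCC=O | starting material
13 | (2R)-1-[5,7-dihydroxy-6-(1-hydroxy-6-methylheptyl)-2,2-dimethyl-3,4-dihydro-2H-chromen-8-yl]-2-methylbutan-1-one, both epimers at the carbinol carbon (not isolated) | CC[C@@H](C)C(=O)c1c2OC(C)(C)CCc2c(O)c(C(O)CCCCC(C)C)c1O | intermediate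
14 | (2R)-1-[7-hydroxy-2,2-dimethyl-6-(6-methylheptylidene)-5-oxo-3,4,5,6-tetrahydro-2H-chromen-8-yl]-2-methylbutan-1-one, alkene geometry not fixed (not isolated) | CC[C@@H](C)C(=O)C1=C(O)C(=CCCCCC(C)C)C(=O)C2=C1OC(C)(C)CC2 | intermediate
15 | 1,1'-[(6-methylheptane-1,1-diyl)bis(5,7-dihydroxy-2,2-dimethyl-3,4-dihydro-2H-chromene-6,8-diyl)]bis[(2R)-2-methylbutan-1-one] | CC[C@@H](C)C(=O)c1c(O)c(C(CCCCC(C)C)c2c(O)c3c(c(C(=O)[C@H](C)CC)c2O)OC(C)(C)CC3)c(O)c2c1OC(C)(C)CC2 | target

**Step count and risks**
Total step count: 7. Longest linear sequence: 7 steps (1 to 15).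

Steps most likely to fail:

1. Step 4 (Proposed new method). The tertiary cation may lose a proton to give a ring-opened methallylamine, or be taken by a second molecule to give oligomers, before the tethered phenol oxygen reaches it. The fallback reverses the order of bond formation with known chemistry; it sets out from 5 and 6 and rejoins the route at 8. Aziridine 6 is N-sulfonylated (2-nitrobenzenesulfonyl chloride, Et3N) to 2,2-dimethyl-1-[(2-nitrophenyl)sulfonyl]aziridine F1. BF3·OEt2-catalysed opening of F1 by the phenol of 5 at the tertiary carbon should give the aryl tert-alkyl ether sulfonamide F2. Paraformaldehyde/TFA should close the seven-membered ring at the carbon ortho to the ether oxygen through the N-sulfonyliminium ion (Pictet–Spengler type) to the N-sulfonyl benzoxazepine F3. PhSH/K2CO3 then removes the sulfonyl group to give 8.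

2. Step 5. The 1,6-diradical may fragment by β-scission of the β-aryloxy radical (loss of isobutene), or the isodiazene may tautomerise to a hydrazone instead of losing N2. The fallback keeps a ring-size change but makes the C–C bonds first; it sets out from 5 and rejoins at 10. A Nickl benzofuran synthesis (lithium phenoxide of 5, (E)-1,4-dibromo-2-methylbut-2-ene, hot toluene) should give the 2-isopropenyl-2,3-dihydrobenzofuran F4 as both C2 epimers. Pd(0)/PBu3 with HCO2H–Et3N should open the allylic aryl ether reductively to the alkenylphenol F5. TsOH in toluene then closes the tertiary cation onto the only free phenol (Markovnikov hydroalkoxylation), a five-to-six ring expansion by opening and reclosure, to give 10.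

3. Step 3. Aminomethylation may stall because an aziridine nitrogen forms an iminium ion reluctantly, and traces of acid may start ring-opening polymerisation of 6. The fallback sets out from 5 and rejoins at 7. Dimethyl(methylidene)ammonium iodide (Eschenmoser's salt) in CH2Cl2 should give the ordinary Mannich base F6. MeI gives the trimethylammonium iodide F7. Warming F7 with 6 and K2CO3 in MeCN should release the ortho-quinone methide, to which the aziridine N–H adds to give 7.

Further compounds
F1 | step 4 | 2,2-dimethyl-1-[(2-nitrophenyl)sulfonyl]aziridine | CC1(C)CN1S(=O)(=O)c1ccccc1[N+](=O)[O-]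
F2 | step 4 | N-{2-[3,5-bis(benzyloxy)-2-[(2R)-2-methylbutanoyl]phenoxy]-2-methylpropyl}-2-nitrobenzenesulfonamide | CC[C@@H](C)C(=O)c1c(OC(C)(C)CNS(=O)(=O)c2ccccc2[N+](=O)[O-])cc(OCc2ccccc2)cc1OCc1ccccc1
F3 | step 4 | (2R)-1-{6,8-bis(benzyloxy)-2,2-dimethyl-4-[(2-nitrophenyl)sulfonyl]-2,3,4,5-tetrahydro-1,4-benzoxazepin-9-yl}-2-methylbutan-1-one | CC[C@@H](C)C(=O)c1c2OC(C)(C)CN(Cc2c(OCc2ccccc2)cc1OCc1ccccc1)S(=O)(=O)c1ccccc1[N+](=O)[O-]
F4 | step 5 | (2R)-1-[4,6-bis(benzyloxy)-2-(prop-1-en-2-yl)-2,3-dihydro-1-benzofuran-7-yl]-2-methylbutan-1-one, both C2 epimers | CC[C@@H](C)C(=O)c1c2OC(C(C)=C)Cc2c(OCc2ccccc2)cc1OCc1ccccc1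
F5 | step 5 | (2R)-1-[4,6-bis(benzyloxy)-2-hydroxy-3-(3-methylbut-3-en-1-yl)phenyl]-2-methylbutan-1-one | CC[C@@H](C)C(=O)c1c(O)c(CCC(C)=C)c(OCc2ccccc2)cc1OCc1ccccc1
F6 | step 3 | (2R)-1-{4,6-bis(benzyloxy)-3-[(dimethylamino)methyl]-2-hydroxyphenyl}-2-methylbutan-1-one | CC[C@@H](C)C(=O)c1c(O)c(CN(C)C)c(OCc2ccccc2)cc1OCc1ccccc1
F7 | step 3 | 1-{2,4-bis(benzyloxy)-6-hydroxy-5-[(2R)-2-methylbutanoyl]phenyl}-N,N,N-trimethylmethanaminium iodide | CC[C@@H](C)C(=O)c1c(O)c(C[N+](C)(C)C)c(OCc2ccccc2)cc1OCc1ccccc1.[I-]
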